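## The problem

The target 20 is a flavone: a 4H-chromen-4-one in which ring A and the pyranone ring C share the C4a–C8a bond and ring B sits on C2. It has no stereocentre, so nothing has to be set and nothing can relay stereochemical information; the difficulty is purely regiochemical. Ring A is a hexasubstituted benzene whose carbons carry, in order, the acyl carbon C4 (on C4a), free hydroxyls on C5 and C6, methoxyls on C7 and C8, and the ring oxygen O1 on C8a. Five neighbouring oxygens that differ only in what they bear must be placed without stepwise oxygenation or selective demethylation, neither of which can be trusted among so many similar positions. Ring C must close through O1 and not through the equally ortho O5, so these two oxygens have to be distinguishable when the pyranone is made. Ring B carries substituents at both ortho positions (2'-OH, 6'-OMe), so the C2–C1' bond is hindered and is best bought ready-made. The 5,6-dihydroxy unit oxidises readily to quinones in base and air, and the pyranone is opened by hydroxide, so the three phenols should be released last and under neutral conditions. The enabling feature is the run C6–C7–C8–C8a: four contiguous oxygen-bearing carbons with the inner two methylated, which is the skeleton of dimethyl squarate 6. C4a with its carboxyl-level carbon C4, and C5 with its oxygen, are the α- and β-carbons of a 3-alkoxyacrylate, so a 4-alkenyl-4-hydroxycyclobutenone made from these two pieces can expand thermally into the complete ring A.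

## Retrosynthesis

**20 from 19.** The three O–benzyl bonds at O5, O6 and O2' are cut. Masking all three phenols as benzyl ethers and keeping the three methoxyls as they are lets one neutral hydrogenolysis finish the synthesis. A Lewis-acid unmasking of methyl ethers would have to choose among six ethers. The forward step must spare the C2–C3 double bond.

**19 from 17.** The O1–C2 bond is cut, giving the 2-hydroxyaryl ynone 17. Against a cut at C2–C1', this keeps the hindered aryl–C2 bond intact. Against a 1,3-diketone route, it needs no acetophenone of ring A. Because O5 is benzylated and only the C8a hydroxyl is free, ring C can close in one sense only. The forward reaction must be 6-endo and not 5-exo.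

**17 from 12 and 15.** The C3–C4 bond is cut between the ester carbon of salicylate 12 and the acetylide 16 derived from alkyne 15. This is the convergent junction: ring B arrives with C2 and C3 already attached. The forward step asks a slim sp nucleophile to acylate on a di-ortho-substituted ester that carries a free phenol.

**15 from 14 from 13.** The alkyne carbon C3 is removed, leading back to aldehyde 14, and then the benzyl group, leading to commercial 2-hydroxy-6-methoxybenzaldehyde 13. The hindered C2–C1' bond is thus present in a purchased compound.

**12 from 11.** The O6–benzyl bond is cut. In hydroquinone 11 the hydroxyl next to the ester (future O1) is hydrogen-bonded to the carbonyl and the other (O6) is not, so the forward alkylation should take the free one.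

**11 from 8.** The C5–C6 bond of ring A is cut, the reverse of the thermal cascade through dienylketene 9 and cyclohexadienone 10. No other single cut of ring A maps all six substituents onto two simple pieces: the squarate brings C6, C7, C8 and C8a with their oxygens, the acrylate brings C4a, C4 and C5 with its benzyloxy group. The precursor is a four-membered carbinol made in one step. The forward reaction needs the hydroxyl to rotate outward on ring opening.

**8 from 5 and 6.** The C4a–C8a bond is cut between the α-carbon of the acrylate and one carbonyl of dimethyl squarate 6. The two carbonyls of 6 are equivalent, so only mono-addition has to be controlled. The alkenyl nucleophile 7 must tolerate its own ester, which points to iodine–magnesium exchange on iodide 5 at low temperature.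

**5 from 3 from 1 and 2.** The C–I bond is cut, leading to 3-benzyloxyacrylate 3, and then the O–C bond of the enol ether, leading to methyl propiolate 1 and benzyl alcohol 2. Both forward steps are standard for 3-alkoxyacrylates and fix the alkene geometry.

## Roads not taken

**Alternative 1:** The cut is the C2–C1' bond, made inside a temporary lactone that ties the C3 carboxyl to O2'.
- Forward step: in aryl ester A2, Pd(OAc)2 with PCy3·HBF4, K2CO3 and pivalic acid would insert zerovalent palladium into the C1' bromide and metalate the chromone C2–H with carboxylate assistance, closing the six-membered lactone A1.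
- Merits: the hindered bond between C2 and a di-ortho-substituted ring is made intramolecularly, the 2'-oxygen arrives through the tether, and the step is late and convergent. For this one bond the approach is at least as secure as anything in the chosen plan.
- Weak points: the acyl half of A2 is a chromone-3-carboxylic acid that already contains the complete ring A, so the hardest part of the target is presupposed. After the coupling, A1 must be opened, decarboxylated and freed of its ketal. Opening a lactone on a 3-acylchromone with hydroxide invites attack at the doubly activated C2 and cleavage of the pyranone.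
- Comparison: the chosen plan avoids forming C2–C1' at all and builds ring A in one step with every substituent placed by connectivity. It pays with a less certain C3–C4 bond formation on a hindered ester.

**Alternative 2:** The cuts are C4a–C5 and O1–C2; rings A and C are folded from a pyranone-masked polyketide.
- Forward step: KOH in methanol would open the 4-pyranone of A4 to a triketone, the C4a carbanion would attack the terminal ester to close ring A, and acid would re-close ring C to give A3.
- Merits: simple polar chemistry with no organometallic reagent and no thermolysis, two rings in one flask, and ring B already in place. The new ring A is symmetrical about the C4a–C7 axis, so closure through either flanking phenol gives the same flavone. In these respects it is better than the chosen plan.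
- Weak points: A3 carries hydrogen on O7 and methyl on O6, the reverse of the target. Methylating O7 is easy, but the 6-methoxyl would then have to be cleaved selectively beside the 7-, 8- and 6'-methoxyls; this is known in type next to a chelated 5-hydroxyl but uncertain here. The side chain of A4 also has to be assembled.
- Comparison: the chosen plan delivers each oxygen with its final alkyl or hydrogen status from the start, so no late dealkylation is needed.

**Alternative 3:** The cuts are O1–C8a and C4–C4a, followed by O1–C2; a ring A aryne inserts into an arylpropiolic acid.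
- Forward step: CsF would generate the aryne from silyl triflate A6. The carboxylate of A7 would add through oxygen at C8a, the aryl anion at C4a would attack the acyl carbon, and the resulting 2-hydroxyaryl ynone would close ring C to give A5.
- Merits: three bonds in one flask, full convergence, and the inherent preference of a 3-alkoxyaryne for attack at the distal carbon matches what is needed. In bond economy this road is better than the chosen one, and it uses the same ring B alkyne 15 (carboxylated to A7).
- Weak points: A5 has hydrogen at C8. The 8-methoxyl would have to be added later by halogenation and methoxylation in the presence of the activated ring B. An aryne already oxygenated at C8 would be flanked on both sides and would lose its regiochemical bias. A6 itself needs a long sequence.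
- Comparison: the chosen plan sets a cheap four-carbon source of C6–C8a against this and places all ring A oxygens before ring C is closed.

Key step: step 4

Remark on the chemistry: 20 is achiral; the stereocentres of 4, 8 and 10 are formed without control and are all destroyed later, so these compounds are carried as racemates or mixtures.

## Route

Step 1
Reactants: 1 methyl propiolate; 2 benzyl alcohol
Product: 3 methyl (2E)-3-(benzyloxy)prop-2-enoate
Conditions: DABCO (10 mol %), CH2Cl2, 0 °C → rt
Reagents that add atoms: none
Why: Amine-catalysed oxa-Michael addition of an alcohol to a propiolate; DABCO adds to the ynoate, the resulting base deprotonates the alcohol, and alkoxide addition with loss of DABCO should give the thermodynamically favoured (E)-3-alkoxyacrylate.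

Step 2
Reactants: 3 methyl (2E)-3-(benzyloxy)prop-2-enoate
Product: 5 methyl (2Z)-3-(benzyloxy)-2-iodoprop-2-enoate, via acetoxy iodide 4 (not isolated)
Conditions: NIS, AcOH, CH2Cl2, rt; then Et3N, rt
Reagents that add atoms: N-iodosuccinimide, O=C1CCC(=O)N1I
Why: Electrophilic iodination at the nucleophilic α-carbon of the enol ether with capture of the oxocarbenium ion by acetate gives 4; E1cB loss of acetic acid with Et3N restores the push–pull alkene with iodine cis to the benzyloxy group, the usual outcome of this iodination–elimination on 3-alkoxyacrylates.

Step 3
Reactants: 5 methyl (2Z)-3-(benzyloxy)-2-iodoprop-2-enoate; 6 dimethyl squarate (3,4-dimethoxycyclobut-3-ene-1,2-dione)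
Product: 8 methyl (2E)-3-(benzyloxy)-2-(1-hydroxy-2,3-dimethoxy-4-oxocyclobut-2-en-1-yl)prop-2-enoate (racemic), via alkenylmagnesium chloride 7 (not isolated)
Conditions: i-PrMgCl·LiCl, THF, −78 °C; then cannulated into 6, THF, −78 → −40 °C; pH 7 buffer
Reagents that add atoms: none
Why: Iodine–magnesium exchange on an electron-poor alkenyl iodide is fast at −78 °C, tolerates the ester and retains the alkene geometry (shown for cyclic 2-iodo-3-alkoxyenoates); the alkenylmagnesium should then add 1,2 to one of the two equivalent ketone carbonyls of the squarate, and the new carbinol centre is racemic and later destroyed.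

Step 4
Reactants: 8 methyl (2E)-3-(benzyloxy)-2-(1-hydroxy-2,3-dimethoxy-4-oxocyclobut-2-en-1-yl)prop-2-enoate
Product: 11 methyl 6-(benzyloxy)-2,5-dihydroxy-3,4-dimethoxybenzoate, via dienylketene 9 (not isolated), via cyclohexadienone 10 (not isolated)
Conditions: degassed toluene (0.02 M), reflux, Ar
Reagents that add atoms: none
Why: Heat should open the cyclobutenone by 4π conrotatory cleavage of the bond between the carbinol carbon and the carbonyl to give dienylketene 9; the closest known reaction is the Moore rearrangement of 4-alkenyl- and 4-aryl-4-hydroxycyclobutenones from squarate esters to hydroquinones. Ring A then closes by a thermal disrotatory 6π electrocyclisation that joins the ketene carbon (C6) to the benzyloxy-bearing alkene carbon (C5) and gives cyclohexadienone 10. Enolisation of 10 removes its only sp3 carbon and gives the aromatic hydroquinone, so no stereocentre survives. The selectivity needed is torquoselectivity: the donor hydroxyl rotates outward, which turns the alkenyl group inward toward the ketene and keeps the hydroxyl away from it, so lactonisation to a furanone is suppressed. Regiochemistry needs no control, since every ring carbon arrives with its substituent: methoxyls on C7 and C8 from the squarate, hydroxyls on C6 and C8a from the two former carbonyl carbons, benzyloxy on C5 and the ester on C4a from the acrylate. The benzyloxy group points inward in 9, but the ketene terminus is linear and carries no substituent to clash with it, and either alkene geometry would converge on the same arene. The ester is a spectator: closure through its carbonyl oxygen would need a seven-membered ring.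

Step 5
Reactants: 11 methyl 6-(benzyloxy)-2,5-dihydroxy-3,4-dimethoxybenzoate
Product: 12 methyl 2,3-bis(benzyloxy)-6-hydroxy-4,5-dimethoxybenzoate
Conditions: BnBr (1.05 equiv), K2CO3, acetone, 50 °C, Ar
Reagents that add atoms: benzyl bromide, BrCc1ccccc1
Why: Williamson etherification; the hydroxyl ortho to the ester is tied up by an intramolecular hydrogen bond and its phenoxide is chelated, so one equivalent of halide with carbonate base should alkylate the other hydroxyl (future O6), the standard selectivity for 2,5-dihydroxybenzoates; exclusion of air protects the hydroquinone.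

Step 6
Reactants: 13 2-hydroxy-6-methoxybenzaldehyde
Product: 14 2-(benzyloxy)-6-methoxybenzaldehyde
Conditions: BnBr, K2CO3, DMF, 60 °C
Reagents that add atoms: benzyl bromide, BrCc1ccccc1
Why: Williamson etherification of a phenol; DMF and mild heating overcome the hydrogen bond to the aldehyde.

Step 7
Reactants: 14 2-(benzyloxy)-6-methoxybenzaldehyde
Product: 15 1-(benzyloxy)-2-ethynyl-3-methoxybenzene
Conditions: dimethyl (1-diazo-2-oxopropyl)phosphonate, K2CO3, MeOH, rt
Reagents that add atoms: dimethyl (1-diazo-2-oxopropyl)phosphonate, COP(=O)(OC)C(=[N+]=[N-])C(C)=O
Why: Seyferth–Gilbert homologation in the Ohira–Bestmann form; methanolysis of the acetyl group frees the diazomethylphosphonate anion, which olefinates the aldehyde, and loss of N2 with 1,2-hydrogen shift in the alkylidene carbene gives the terminal alkyne under conditions that spare the benzyl ether.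

Step 8
Reactants: 15 1-(benzyloxy)-2-ethynyl-3-methoxybenzene; 12 methyl 2,3-bis(benzyloxy)-6-hydroxy-4,5-dimethoxybenzoate
Product: 17 1-[2,3-bis(benzyloxy)-6-hydroxy-4,5-dimethoxyphenyl]-3-[2-(benzyloxy)-6-methoxyphenyl]prop-2-yn-1-one, via lithium acetylide 16 (not isolated)
Conditions: 15 (2.5 equiv), n-BuLi (2.4 equiv), THF, −78 °C; then 12, −78 → 0 °C; aq. NH4Cl
Reagents that add atoms: none
Why: Acylation of a lithium acetylide by a methyl ester, a known ynone synthesis; the first equivalent deprotonates the phenol, the lithium phenoxide holds the ester coplanar and chelated so the linear nucleophile can add from above the ring plane, and the ynone formed is a phenoxide-conjugated ketone that should resist a second addition; the excess of 15 is recovered.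

Step 9
Reactants: 17 1-[2,3-bis(benzyloxy)-6-hydroxy-4,5-dimethoxyphenyl]-3-[2-(benzyloxy)-6-methoxyphenyl]prop-2-yn-1-one
Product: 19 5,6-bis(benzyloxy)-2-[2-(benzyloxy)-6-methoxyphenyl]-7,8-dimethoxy-4H-chromen-4-one, via enaminone 18 (not isolated)
Conditions: Et2NH, EtOH, rt → 60 °C
Reagents that add atoms: none
Why: Conjugate addition of the secondary amine to the ynone gives β-enaminone 18, in which only the amine-bearing carbon is electrophilic; intramolecular addition–elimination by the free phenol then closes ring C in the 6-endo sense with loss of Et2NH, so the 5-exo route to an aurone is closed off, and only O1 can react because O5 is benzylated.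

Step 10
Reactants: 19 5,6-bis(benzyloxy)-2-[2-(benzyloxy)-6-methoxyphenyl]-7,8-dimethoxy-4H-chromen-4-one
Product: 20 5,6-dihydroxy-2-(2-hydroxy-6-methoxyphenyl)-7,8-dimethoxy-4H-chromen-4-one (5,6,2'-trihydroxy-7,8,6'-trimethoxyflavone)
Conditions: H2 (1 atm), 10% Pd/C, EtOAc–MeOH, rt
Reagents that add atoms: none
Why: Hydrogenolysis of three aryl benzyl ethers over Pd/C under neutral conditions; the vinylogous-ester C2–C3 double bond of a flavone is reduced much more slowly and the methyl ethers are inert, and the product is kept from air during isolation.

## Compound list

1 | methyl propiolate | C#CC(=O)OC | starting material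
2 | benzyl alcohol | OCc1ccccc1 | starting material
3 | methyl (2E)-3-(benzyloxy)prop-2-enoate | COC(=O)/C=C/OCc1ccccc1 | intermediate
4 | methyl 3-(acetyloxy)-3-(benzyloxy)-2-iodopropanoate (racemic mixture of diastereomers) | COC(=O)C(I)C(OC(C)=O)OCc1ccccc1 | intermediate
5 | methyl (2Z)-3-(benzyloxy)-2-iodoprop-2-enoate | COC(=O)/C(I)=C/OCc1ccccc1 | intermediate
6 | dimethyl squarate (3,4-dimethoxycyclobut-3-ene-1,2-dione) | COC1=C(OC)C(=O)C1=O | starting material
7 | [(1Z)-2-(benzyloxy)-1-(methoxycarbonyl)ethenyl]magnesium chloride (LiCl complex) | COC(=O)/C([Mg]Cl)=C/OCc1ccccc1 | intermediate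
8 | methyl (2E)-3-(benzyloxy)-2-(1-hydroxy-2,3-dimethoxy-4-oxocyclobut-2-en-1-yl)prop-2-enoate (racemic) | COC(=O)/C(=C/OCc1ccccc1)C1(O)C(OC)=C(OC)C1=O | intermediate
9 | methyl (2E,3Z)-2-[(benzyloxy)methylidene]-3-hydroxy-4,5-dimethoxy-6-oxohexa-3,5-dienoate | O=C=C(OC)/C(OC)=C(O)\C(C(=O)OC)=C/OCc1ccccc1 | intermediate
10 | methyl 6-(benzyloxy)-2-hydroxy-3,4-dimethoxy-5-oxocyclohexa-1,3-diene-1-carboxylate (racemic) | COC(=O)C1=C(O)C(OC)=C(OC)C(=O)C1OCc1ccccc1 | intermediate
11 | methyl 6-(benzyloxy)-2,5-dihydroxy-3,4-dimethoxybenzoate | COC(=O)c1c(O)c(OC)c(OC)c(O)c1OCc1ccccc1 | intermediate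
12 | methyl 2,3-bis(benzyloxy)-6-hydroxy-4,5-dimethoxybenzoate | COC(=O)c1c(O)c(OC)c(OC)c(OCc2ccccc2)c1OCc1ccccc1 | intermediate
13 | 2-hydroxy-6-methoxybenzaldehyde | COc1cccc(O)c1C=O | starting material
14 | 2-(benzyloxy)-6-methoxybenzaldehyde | COc1cccc(OCc2ccccc2)c1C=O | intermediate
15 | 1-(benzyloxy)-2-ethynyl-3-methoxybenzene | COc1cccc(OCc2ccccc2)c1C#C | intermediate
16 | {[2-(benzyloxy)-6-methoxyphenyl]ethynyl}lithium | COc1cccc(OCc2ccccc2)c1C#C[Li] | intermediate
17 | 1-[2,3-bis(benzyloxy)-6-hydroxy-4,5-dimethoxyphenyl]-3-[2-(benzyloxy)-6-methoxyphenyl]prop-2-yn-1-one | COc1cccc(OCc2ccccc2)c1C#CC(=O)c1c(O)c(OC)c(OC)c(OCc2ccccc2)c1OCc1ccccc1 | intermediate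
18 | (2E)-1-[2,3-bis(benzyloxy)-6-hydroxy-4,5-dimethoxyphenyl]-3-[2-(benzyloxy)-6-methoxyphenyl]-3-(diethylamino)prop-2-en-1-one | COc1cccc(OCc2ccccc2)c1/C(N(CC)CC)=C\C(=O)c1c(O)c(OC)c(OC)c(OCc2ccccc2)c1OCc1ccccc1 | intermediate
19 | 5,6-bis(benzyloxy)-2-[2-(benzyloxy)-6-methoxyphenyl]-7,8-dimethoxy-4H-chromen-4-one | COc1cccc(OCc2ccccc2)c1-c1cc(=O)c2c(OCc3ccccc3)c(OCc3ccccc3)c(OC)c(OC)c2o1 | intermediate
20 | 5,6-dihydroxy-2-(2-hydroxy-6-methoxyphenyl)-7,8-dimethoxy-4H-chromen-4-one | COc1cccc(O)c1-c1cc(=O)c2c(O)c(O)c(OC)c(OC)c2o1 | target

## Step count and risks

Total step count: 10. Longest linear sequence: 8 steps (steps 1–5 and 8–10, from methyl propiolate 1 to 20); the ring B branch (steps 6 and 7) joins at step 8.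

**Step 4 (key step).** The most likely failure is capture of the ketene by the free tertiary hydroxyl after a minor inward rotation, giving a furanone. A second is air oxidation of the electron-rich hydroquinone during thermolysis and the basic alkylation that follows.
- Fallback: it sets out from 8, which is silylated (TBSOTf, 2,6-lutidine, CH2Cl2, −78 °C) to methyl (2E)-3-(benzyloxy)-2-{1-[(tert-butyldimethylsilyl)oxy]-2,3-dimethoxy-4-oxocyclobut-2-en-1-yl}prop-2-enoate F1. Thermolysis in toluene should give, by the same cascade, methyl 2-(benzyloxy)-6-[(tert-butyldimethylsilyl)oxy]-3-hydroxy-4,5-dimethoxybenzoate F2, in which the former carbinol oxygen is capped and only O6 is free. Benzylation (BnBr, K2CO3, acetone) gives methyl 2,3-bis(benzyloxy)-6-[(tert-butyldimethylsilyl)oxy]-4,5-dimethoxybenzoate F3, and fluoride (TBAF buffered with AcOH, THF, 0 °C) returns to the route at 12.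
- What it changes: no nucleophilic hydroxyl and no free hydroquinone is present, and the two oxygens are assigned without the hydrogen-bond argument.

**Step 3.** The ester-stabilised alkenylmagnesium 7 is a weak nucleophile, so carbonyl addition may be sluggish and the reagent may decompose on warming; double addition to 6 is also possible.
- Fallback: it sets out from 5 and 6 and forms the same bond by a Nozaki–Hiyama–Kishi coupling (CrCl2, catalytic NiCl2, DMF, rt). The alkenylchromium species is generated in the presence of the highly electrophilic squarate, is stable at room temperature and tolerates the ester. It returns to the route at 8 and makes no new compound (F0).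

**Step 8.** The lithium phenoxide donates into the ester and both ortho positions are substituted, so addition may stop short. The phenoxide ynone may also ring-close in the flask in either sense.
- Fallback: it sets out from 12 and goes through the aldehyde oxidation level. Reduction (LiAlH4, THF, 0 °C) gives 3,4-bis(benzyloxy)-2-(hydroxymethyl)-5,6-dimethoxyphenol F4. Oxidation with MnO2 (CH2Cl2) gives 2,3-bis(benzyloxy)-6-hydroxy-4,5-dimethoxybenzaldehyde F5. Addition of acetylide 16 (2.2 equiv, THF, −78 °C) gives 3,4-bis(benzyloxy)-2-{3-[2-(benzyloxy)-6-methoxyphenyl]-1-hydroxyprop-2-yn-1-yl}-5,6-dimethoxyphenol F6. A second MnO2 oxidation returns to the route at 17.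

**Step 9.** Conjugate addition of the amine at the alkyne carbon next to the di-ortho-substituted ring B may be slow, which would let direct 5-exo closure to an aurone compete.
- Fallback: it sets out from 17 and triggers closure with an electrophile instead. ICl (CH2Cl2, −78 °C) places positive charge on the alkyne carbon next to the electron-rich ring B, so the phenol should attack there and give 5,6-bis(benzyloxy)-2-[2-(benzyloxy)-6-methoxyphenyl]-3-iodo-7,8-dimethoxy-4H-chromen-4-one F7. Hydrogenolysis with added NaOAc (H2, Pd/C, EtOAc–MeOH) removes the iodine together with the benzyl groups and arrives at 20.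

**Step 10.** The C2–C3 double bond may be over-reduced if cleavage of the hindered 5-benzyl ether is slow, and the catechol may oxidise during work-up.
- Fallback: it sets out from 19 and cleaves the benzyl ethers with a Lewis acid and a cation scavenger (BCl3, pentamethylbenzene, CH2Cl2, −78 °C), conditions that leave aryl methyl ethers and the enone untouched. It arrives at 20 and makes no new compound (F0).

## Further compounds

F1 | step 4 | methyl (2E)-3-(benzyloxy)-2-{1-[(tert-butyldimethylsilyl)oxy]-2,3-dimethoxy-4-oxocyclobut-2-en-1-yl}prop-2-enoate (racemic) | COC(=O)/C(=C/OCc1ccccc1)C1(O[Si](C)(C)C(C)(C)C)C(OC)=C(OC)C1=O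
F2 | step 4 | methyl 2-(benzyloxy)-6-[(tert-butyldimethylsilyl)oxy]-3-hydroxy-4,5-dimethoxybenzoate | COC(=O)c1c(O[Si](C)(C)C(C)(C)C)c(OC)c(OC)c(O)c1OCc1ccccc1
F3 | step 4 | methyl 2,3-bis(benzyloxy)-6-[(tert-butyldimethylsilyl)oxy]-4,5-dimethoxybenzoate | COC(=O)c1c(O[Si](C)(C)C(C)(C)C)c(OC)c(OC)c(OCc2ccccc2)c1OCc1ccccc1
F0 | step 3 | none | none
F4 | step 8 | 3,4-bis(benzyloxy)-2-(hydroxymethyl)-5,6-dimethoxyphenol | OCc1c(O)c(OC)c(OC)c(OCc2ccccc2)c1OCc1ccccc1
F5 | step 8 | 2,3-bis(benzyloxy)-6-hydroxy-4,5-dimethoxybenzaldehyde | O=Cc1c(O)c(OC)c(OC)c(OCc2ccccc2)c1OCc1ccccc1
F6 | step 8 | 3,4-bis(benzyloxy)-2-{3-[2-(benzyloxy)-6-methoxyphenyl]-1-hydroxyprop-2-yn-1-yl}-5,6-dimethoxyphenol (racemic) | COc1cccc(OCc2ccccc2)c1C#CC(O)c1c(O)c(OC)c(OC)c(OCc2ccccc2)c1OCc1ccccc1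
F7 | step 9 | 5,6-bis(benzyloxy)-2-[2-(benzyloxy)-6-methoxyphenyl]-3-iodo-7,8-dimethoxy-4H-chromen-4-one | COc1cccc(OCc2ccccc2)c1-c1oc2c(OC)c(OC)c(OCc3ccccc3)c(OCc3ccccc3)c2c(=O)c1I
F0 | step 10 | none | none
A1 | alternative 1 | lactone joining the C3 carboxyl to O2' of 5,6-(diphenylmethylenedioxy)-2'-hydroxy-7,8,6'-trimethoxyflavone (chromeno[4,3-b]chromene-6,7-dione core) | COc1cccc2OC(=O)c3c(oc4c(OC)c(OC)c5OC(c6ccccc6)(c6ccccc6)Oc5c4c3=O)-c12
A2 | alternative 1 | 2-bromo-3-methoxyphenyl 5,6-(diphenylmethylenedioxy)-7,8-dimethoxy-4-oxo-4H-chromene-3-carboxylate | COc1cccc(OC(=O)c2coc3c(OC)c(OC)c4OC(c5ccccc5)(c5ccccc5)Oc4c3c2=O)c1Br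
A3 | alternative 2 | 2-[2-(benzyloxy)-6-methoxyphenyl]-5,7-dihydroxy-6,8-dimethoxy-4H-chromen-4-one | COc1cccc(OCc2ccccc2)c1-c1cc(=O)c2c(O)c(OC)c(O)c(OC)c2o1
A4 | alternative 2 | methyl 4-{6-[2-(benzyloxy)-6-methoxyphenyl]-4-oxo-4H-pyran-2-yl}-2,4-dimethoxy-3-oxobutanoate (mixture of stereoisomers) | COC(=O)C(OC)C(=O)C(OC)c1cc(=O)cc(-c2c(OC)cccc2OCc2ccccc2)o1
A5 | alternative 3 | 2-[2-(benzyloxy)-6-methoxyphenyl]-5,6-(diphenylmethylenedioxy)-7-methoxy-4H-chromen-4-one | COc1cccc(OCc2ccccc2)c1-c1cc(=O)c2c3OC(c4ccccc4)(c4ccccc4)Oc3c(OC)cc2o1
A6 | alternative 3 | 7-methoxy-2,2-diphenyl-4-(trimethylsilyl)-1,3-benzodioxol-5-yl trifluoromethanesulfonate | COc1cc(OS(=O)(=O)C(F)(F)F)c([Si](C)(C)C)c2OC(c3ccccc3)(c3ccccc3)Oc12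
A7 | alternative 3 | 3-[2-(benzyloxy)-6-methoxyphenyl]prop-2-ynoic acid | COc1cccc(OCc2ccccc2)c1C#CC(=O)O
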